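**Assumptions:** (S)-BINOL/Ti(OiPr)4 is taken to direct Chan's diene to the Si face of the aryl aldehyde, giving the (S)-carbinol; this sense is recalled from precedent, not verified, so check it on compound 4 (Mosher ester) and switch to (R)-BINOL if it is opposite. Chan's diene is taken as a catalogue reagent; otherwise it is two routine steps from methyl acetoacetate.

**Retrosynthetic overview**
1. Target 12 ⇐ 11 by methylation of the free, non-chelated 7-OH only.
2. 11 ⇐ acyclic ketene dithioacetal 6 + methoxyacetone 7: one flask forms O1–C8a, C8–C8a and C5–C6; ring C closes first, ring A second.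
3. 6 ⇐ δ-hydroxy-β-ketoester 4 + CS2/MeI (the CS2 carbon becomes C8a, the ester carbon becomes C5).
4. 4 ⇐ veratraldehyde 1 + Chan's diene 2 by catalytic asymmetric vinylogous Mukaiyama aldol; this sets C2 as S, and its C–O bond is never broken afterwards.

**Route**

Step 1
Reactants: 1 3,4-dimethoxybenzaldehyde; 2 Chan's diene (1-methoxy-1,3-bis(trimethylsilyloxy)buta-1,3-diene)
Product: 4 methyl (5S)-5-(3,4-dimethoxyphenyl)-5-hydroxy-3-oxopentanoate, via bis-silyl aldol adduct 3 (not isolated)
Conditions: (S)-BINOL (10 mol%), Ti(OiPr)4 (10 mol%), 4 Å MS, THF, −78 °C→rt; then TFA, −78 °C→rt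
Reagents that add atoms: none
Why: The Ti(IV)–BINOL-catalysed vinylogous Mukaiyama aldol of Chan's diene reacts only at the diene γ-carbon and gives δ-hydroxy-β-ketoesters of aromatic aldehydes in high ee, Si-face attack under the (S)-BINOL complex setting the carbinol carbon as S.

Step 2
Reactants: 4 methyl (5S)-5-(3,4-dimethoxyphenyl)-5-hydroxy-3-oxopentanoate
Product: 6 methyl (5S)-2-[bis(methylsulfanyl)methylidene]-5-(3,4-dimethoxyphenyl)-5-hydroxy-3-oxopentanoate, via methyl dithioester 5 (not isolated)
Conditions: K2CO3 (2.5 equiv), CS2 (1.2 equiv), DMF, 0 °C; then MeI (2.4 equiv), 0 °C→rt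
Reagents that add atoms: carbon disulfide, S=C=S; iodomethane, CI
Why: Standard α-oxoketene dithioacetal formation, in which carbonate deprotonates only the β-ketoester CH2 (not the alcohol), the enolate adds to CS2 and two S-methylations follow, leaving the stereocentre untouched.

Step 3
Reactants: 6 methyl (5S)-2-[bis(methylsulfanyl)methylidene]-5-(3,4-dimethoxyphenyl)-5-hydroxy-3-oxopentanoate; 7 methoxyacetone (1-methoxypropan-2-one)
Product: 11 (2S)-2-(3,4-dimethoxyphenyl)-5,7-dihydroxy-6-methoxy-2,3-dihydro-4H-chromen-4-one, via lithium 3-methoxyprop-1-en-2-olate 8 (not isolated), via 6-methylsulfanyl dihydropyranone ester 9 (not isolated), via 6-(3-methoxy-2-oxopropyl) dihydropyranone ester 10 (not isolated)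
Conditions: 6, LiHMDS (1.1 equiv), THF, −78→0 °C; then add to 8 [7 (1.5 equiv), LDA (1.5 equiv), THF, −78 °C] + LiHMDS (2.5 equiv), −78 °C→rt; AcOH quench at −78 °C
Reagents that add atoms: none
Why: Proposed new method: the lithium alkoxide of 6 displaces one SMe by 6-endo addition–elimination to give pyranone 9 (ring C), the kinetic CH3-side enolate 8 displaces the second SMe to give 10, and excess amide base generates the α-methoxy carbanion of 10, which closes on the neighbouring ester and aromatises to the resorcinol ring (ring A); the C2–O bond is never broken and the anionic intermediates resist retro-oxa-Michael opening, so the S centre is carried through; closest known chemistry is the Junjappa–Ila [3+3] benzannulation of α-oxoketene dithioacetals, SMe displacement by phenolic OH in 2-(methylsulfanyl)chromone synthesis, and Staunton–Weinreb/Harris-type Dieckmann aromatisation.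

Step 4
Reactants: 11 (2S)-2-(3,4-dimethoxyphenyl)-5,7-dihydroxy-6-methoxy-2,3-dihydro-4H-chromen-4-one
Product: 12 (2S)-2-(3,4-dimethoxyphenyl)-5-hydroxy-6,7-dimethoxy-2,3-dihydro-4H-chromen-4-one
Conditions: TMSCHN2 (1.5 equiv), MeOH/CH2Cl2 (1:4), 0 °C→rt; AcOH quench
Reagents that add atoms: trimethylsilyldiazomethane, C[Si](C)(C)C=[N+]=[N-]
Why: Diazoalkane O-methylation under neutral conditions takes the acidic, non-chelated 7-OH and leaves the 5-OH (hydrogen-bonded to C4=O) alone, and without base the flavanone cannot open to the chalcone, so C2 stays S.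

**Compound list**
1 | 3,4-dimethoxybenzaldehyde (veratraldehyde) | COc1ccc(C=O)cc1OC | starting material
2 | Chan's diene, 1-methoxy-1,3-bis(trimethylsilyloxy)buta-1,3-diene | COC(O[Si](C)(C)C)=CC(=C)O[Si](C)(C)C | starting material
3 | methyl (5S)-5-(3,4-dimethoxyphenyl)-3,5-bis(trimethylsilyloxy)pent-2-enoate (enol ether geometry not defined) | COc1ccc([C@@H](O[Si](C)(C)C)CC(O[Si](C)(C)C)=CC(=O)OC)cc1OC | intermediate
4 | methyl (5S)-5-(3,4-dimethoxyphenyl)-5-hydroxy-3-oxopentanoate | COc1ccc([C@@H](O)CC(=O)CC(=O)OC)cc1OC | intermediate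
5 | methyl (5S)-5-(3,4-dimethoxyphenyl)-5-hydroxy-2-[(methylsulfanyl)carbonothioyl]-3-oxopentanoate (C2 enolised, not defined) | COc1ccc([C@@H](O)CC(=O)C(C(=O)OC)C(=S)SC)cc1OC | intermediate
6 | methyl (5S)-2-[bis(methylsulfanyl)methylidene]-5-(3,4-dimethoxyphenyl)-5-hydroxy-3-oxopentanoate | COc1ccc([C@@H](O)CC(=O)C(C(=O)OC)=C(SC)SC)cc1OC | intermediate
7 | methoxyacetone (1-methoxypropan-2-one) | COCC(C)=O | starting material
8 | lithium 3-methoxyprop-1-en-2-olate (kinetic enolate of 7) | [Li+].[O-]C(=C)COC | intermediate
9 | methyl (2S)-2-(3,4-dimethoxyphenyl)-6-(methylsulfanyl)-4-oxo-3,4-dihydro-2H-pyran-5-carboxylate | COc1ccc([C@@H]2CC(=O)C(C(=O)OC)=C(SC)O2)cc1OC | intermediate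
10 | methyl (2S)-2-(3,4-dimethoxyphenyl)-6-(3-methoxy-2-oxopropyl)-4-oxo-3,4-dihydro-2H-pyran-5-carboxylate | COc1ccc([C@@H]2CC(=O)C(C(=O)OC)=C(CC(=O)COC)O2)cc1OC | intermediate
11 | (2S)-2-(3,4-dimethoxyphenyl)-5,7-dihydroxy-6-methoxy-2,3-dihydro-4H-chromen-4-one | COc1ccc([C@@H]2CC(=O)c3c(cc(O)c(OC)c3O)O2)cc1OC | intermediate
12 | (2S)-2-(3,4-dimethoxyphenyl)-5-hydroxy-6,7-dimethoxy-2,3-dihydro-4H-chromen-4-one | COc1ccc([C@@H]2CC(=O)c3c(cc(OC)c(OC)c3O)O2)cc1OC | target

**Totals:** 4 steps; longest linear sequence 4 steps.

**Steps most likely to fail**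

1. Step 3 (key step). Several things can go wrong:
- methoxyacetone may react through its OMe-bearing carbon, giving the 8-methoxy isomer;
- the alkoxide may lactonise onto the ester instead of displacing SMe;
- the ketone enol oxygen may acylate instead of the carbon (α-pyrone instead of ring A);
- retro-aldol of the lithium aldolate may lower the ee.

Fallback, from 4 back to 10: condense 4 with N,N-dimethylacetamide dimethyl acetal to give the enaminone methyl (5S)-2-[1-(dimethylamino)ethylidene]-5-(3,4-dimethoxyphenyl)-5-hydroxy-3-oxopentanoate F1. Close this with TFA to methyl (2S)-2-(3,4-dimethoxyphenyl)-6-methyl-4-oxo-3,4-dihydro-2H-pyran-5-carboxylate F2, so that ring C is made alone under acid and C8 is already in place. Deprotonate the 6-methyl group of F2 (LDA, THF, −78 °C) and acylate with methyl methoxyacetate; this gives the anion of 10, which is taken on with LiHMDS to 11 as in the main route. The nucleophilic C3 partner is replaced by an electrophilic C2 partner, so the regiochemistry question disappears.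

2. Step 2. The β-hydroxy ketone may undergo retro-aldol or dehydration under carbonate/DMF, or close early to 9 with loss of control.

Fallback, from 1 back to 6: make the dithioacetal before the aldol. Methyl acetoacetate with CS2/K2CO3/MeI gives methyl 2-[bis(methylsulfanyl)methylidene]-3-oxobutanoate F3, which has no sensitive carbinol. Convert F3 to its boron enolate with the Ipc2BCl antipode that attacks the Si face (Et3N, Et2O, −78 °C) and add it to 1, with a non-oxidative work-up (diethanolamine) to spare the sulfides; this gives 6 directly. The ee is expected to be lower and would be upgraded by crystallisation or chiral chromatography.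

3. Step 1. The electron-rich aldehyde is a sluggish electrophile, so conversion and ee may be below those of simple benzaldehydes.

Fallback, from 1 back to 4: homologate 1 with methyl diazoacetate and SnCl2 (Roskamp) to methyl 3-(3,4-dimethoxyphenyl)-3-oxopropanoate F4. Hydrogenate F4 with RuCl2[(R)-BINAP]/H2 in MeOH (Noyori) to methyl (3S)-3-(3,4-dimethoxyphenyl)-3-hydroxypropanoate F5. Extend F5 with excess lithium enolate of methyl acetate (THF, −78→−20 °C, crossed Claisen as in statin side-chain chemistry) to 4. The stereocentre then comes from ketone reduction instead of C–C bond formation.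

**Further compounds**
F1 | step 3 | methyl (5S)-2-[1-(dimethylamino)ethylidene]-5-(3,4-dimethoxyphenyl)-5-hydroxy-3-oxopentanoate | COc1ccc([C@@H](O)CC(=O)C(C(=O)OC)=C(C)N(C)C)cc1OC
F2 | step 3 | methyl (2S)-2-(3,4-dimethoxyphenyl)-6-methyl-4-oxo-3,4-dihydro-2H-pyran-5-carboxylate | COc1ccc([C@@H]2CC(=O)C(C(=O)OC)=C(C)O2)cc1OC
F3 | step 2 | methyl 2-[bis(methylsulfanyl)methylidene]-3-oxobutanoate | CC(=O)C(C(=O)OC)=C(SC)SC
F4 | step 1 | methyl 3-(3,4-dimethoxyphenyl)-3-oxopropanoate | COc1ccc(C(=O)CC(=O)OC)cc1OC
F5 | step 1 | methyl (3S)-3-(3,4-dimethoxyphenyl)-3-hydroxypropanoate | COc1ccc([C@@H](O)CC(=O)OC)cc1OC
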